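(The earlier runs and the new flask are calculated for an exercise, and the scatter is random.)

- Start from maple's slowness: 14.5% target at 6.00 min, against 43.6% in oak, with 0.029 M and 0.087 M charged. Yields hide what that gap means, so count turnovers.

| setting | maple | oak | winter | spring | dusk | autumn |
|---|---|---|---|---|---|---|
| starting material | 0.029 M | 0.087 M | 0.040 M | 0.050 M | 0.080 M | 0.12 M |
| partner | 1 equiv | 1 equiv | 1.00 equiv | 1.00 equiv | 1.00 equiv | 1.00 equiv |
| remark | run made earlier | run made earlier |  |  |  |  |
| time |  |  | 12 min | 12 min | 12 min | 12 min |

| run | time / min | target / % |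
|---|---|---|
| maple | 1.00 | 3.0 |
| maple | 2.00 | 5.7 |
| maple | 3.00 | 8.2 |
| maple | 4.00 | 10.2 |
| maple | 5.00 | 12.7 |
| maple | 6.00 | 14.5 |
| oak | 1.00 | 12.8 |
| oak | 2.00 | 22.6 |
| oak | 3.00 | 29.4 |
| oak | 4.00 | 35.3 |
| oak | 5.00 | 39.9 |
| oak | 6.00 | 43.6 |

(each reading ± 0.3 percentage points)

- in percentages every species weighs as the starting material in it: one homo dimer counts as two
- what may be going on: starting material + partner -> target; 2 starting material -> homo dimer
- "hardly changes" means that all values lie within two and a half points (for a concentration: within two and a half percent of the largest)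

- [target] at the end for winter, spring, dusk, autumn, in this order
- the course of these numbers from the first flask to the last (hardly changes / rises all the way / falls all the way / rises, then falls / falls, then rises)

- Define the turnover count N as charged c(starting material) over remaining c(starting material), raised to the power 1.50, minus one. Take the remainder as charge minus target, which counts homo dimer as nil, since the runs read target and nothing else.
- Test it on oak: N per minute reads 0.228 min⁻¹ at 1.00 min, 0.229 min⁻¹ at 3.00 min and, at 6.00 min, the turnover clock rate, N per minute in oak, 0.227 min⁻¹.
- Compare maple, whose clock reads 0.0441 min⁻¹. The two clocks give a concentration exponent of 1.49 as a reading, the power that straightened time, so read an overall order of 2.50.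
- Scale oak's clock by that power at 1.00 equiv of partner. Over 12 min, N becomes 0.849, 1.19, 2.40 and 4.41.
- Invert the count, and my row for c(target) reads 0.0134 M, 0.0203 M, 0.0446 M and 0.0811 M.
- Set that beside your forecast of 0.0132 M, 0.0198 M, 0.0425 M and 0.076 M, course rises all the way, reached with “a 9–15% reduction for dimer loss”. We share the course, but my autumn number stands higher than yours.

- The flask gives 0.0136 M, 0.0205 M, 0.0448 M and 0.0813 M, course rises all the way, so your forecast held.

    starting material + partner → target, rate k1*[starting material]*[partner]^1.5 (k = 0.100 M⁻¹·⁵ s⁻¹)
    2 starting material → homo dimer (k = 1.00 × 10⁻⁴ M⁻¹ s⁻¹)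

- Autumn carries 0.496% homo dimer at 12.0 min beside 67.7% target, and the step to homo dimer shifts autumn's c(target) by a negligible amount. Run the clock on winter to 120 min: N reaches 8.49, which means 77.7% target, and winter stands at 77.6%.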